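**Retrosynthetic overview**
1. Target ⇐ its hexa-O-benzyl ether by global hydrogenolysis; the gallate ester is carried in from the start, so there is no late esterification.
2. Hexabenzyl ether ⇐ one-pot union of an A-ring o-quinone methide (C4, aromatic ring, O1) with the chiral-ion-paired enolate of a phenacyl gallate (C2, C3, B ring, ester): C3–C4 by asymmetric Michael addition (sets C3), O1–C2 by hemiketalisation.
3. Ring order in that pot: the pyran closes first (hemiketal); on acidification the 3-O-galloyl group and the C2 cation close a cis-fused 1,3-dioxolan-2-ylium ring, which hydride opens at C2 (sets C2, 2,3-cis).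
4. o-Quinone methide precursor (benzylic sulfone) ⇐ 2,4,6-trihydroxybenzaldehyde; phenacyl gallate ⇐ α-bromoketone + tri-O-benzylgallic acid.

Assumption: the SMILES is read as (2R,3R), 2,3-cis, i.e. (−)-epiafzelechin 3-O-gallate; benzyl bromide and other small reagents are not numbered.

**Step 1**
Reactants: 1 2,4,6-trihydroxybenzaldehyde
Product: 2 2,4-bis(benzyloxy)-6-hydroxybenzaldehyde
Conditions: BnBr (2.05 equiv), K2CO3 (2.2 equiv), DMF, 0 °C → rt
Reagents that add atoms: benzyl bromide, BrCc1ccccc1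
Why: Williamson etherification in which the 4-OH and one ortho-OH are alkylated while the remaining ortho-OH, held in a hydrogen bond to the formyl group, is the least nucleophilic and stays free.

**Step 2**
Reactants: 2 2,4-bis(benzyloxy)-6-hydroxybenzaldehyde
Product: 4 3,5-bis(benzyloxy)-2-[(4-methylbenzenesulfonyl)methyl]phenol, via salicyl alcohol 3 (not isolated)
Conditions: NaBH4, THF/MeOH, 0 °C; then TolSO2Na (3 equiv), HCO2H/H2O, 0 °C → rt
Reagents that add atoms: sodium 4-methylbenzenesulfinate, [Na+].[O-]S(=O)c1ccc(C)cc1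
Why: Borohydride reduction gives the very electron-rich salicyl alcohol, which ionises under mild acid to a stabilised o-hydroxybenzyl cation that sulfinate captures at sulfur (SN1-type sulfinate alkylation), giving a storable, base-triggered o-quinone methide precursor.

**Step 3**
Reactants: 5 1-[4-(benzyloxy)phenyl]-2-bromoethan-1-one; 6 3,4,5-tris(benzyloxy)benzoic acid
Product: 7 2-[4-(benzyloxy)phenyl]-2-oxoethyl 3,4,5-tris(benzyloxy)benzoate
Conditions: K2CO3, DMF, rt
Reagents that add atoms: none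
Why: SN2 O-alkylation of the carboxylate by the α-bromoketone (phenacyl ester formation).

**Step 4 (key step)**
Reactants: 4 3,5-bis(benzyloxy)-2-[(4-methylbenzenesulfonyl)methyl]phenol; 7 2-[4-(benzyloxy)phenyl]-2-oxoethyl 3,4,5-tris(benzyloxy)benzoate
Product: 12 (2R,3R)-5,7-bis(benzyloxy)-2-[4-(benzyloxy)phenyl]-3,4-dihydro-2H-chromen-3-yl 3,4,5-tris(benzyloxy)benzoate, via o-quinone methide 8 (not isolated), via keto-phenol 9 (not isolated), via hemiketal 10 (not isolated), via acyloxonium ion 11 (not isolated)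
Conditions: 4 (1.2 equiv), N-(2,3,4-trifluorobenzyl)hydrocinchoninium bromide (10 mol %), Cs2CO3 (2.5 equiv), PhMe/CH2Cl2, −30 °C; then Et3SiH (6 equiv), CF3CO2H (excess), −30 → 0 °C, same flask
Reagents that add atoms: none
Why: Proposed new method: carbonate releases o-quinone methide 8 from 4 by loss of sulfinate while the chiral cinchoninium cation ion-pairs with the Z-enolate of 7, so a face-selective Michael addition (closest known types: cinchona phase-transfer alkylation and Michael addition of α-oxygenated aryl ketone "glycolate" enolates, where cinchonidinium salts give S and the cinchoninium series is therefore expected to give R, and base-triggered additions to sulfone-derived o-quinone methides) sets C3 as R in 9, the phenoxide closes the pyran as hemiketal 10, and on acidification the 3-O-galloyl carbonyl captures the C2 oxocarbenium as the cis-fused dioxolan-2-ylium ring of 11, so that Et3SiH delivers hydride to C2 anti to that bridge (ionic hydrogenation/reductive etherification under neighbouring-group control, known to give 2,3-cis-3-acyloxyflavans) and sets C2 as R.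

**Step 5**
Reactants: 12 (2R,3R)-5,7-bis(benzyloxy)-2-[4-(benzyloxy)phenyl]-3,4-dihydro-2H-chromen-3-yl 3,4,5-tris(benzyloxy)benzoate
Product: 13 (2R,3R)-5,7-dihydroxy-2-(4-hydroxyphenyl)-3,4-dihydro-2H-chromen-3-yl 3,4,5-trihydroxybenzoate
Conditions: H2 (1 atm), 20% Pd(OH)2/C, THF/MeOH, rt
Reagents that add atoms: none
Why: Catalytic hydrogenolysis removes all six O-benzyl groups (global debenzylation) under neutral conditions that, as in catechin gallate chemistry, leave the ester, the cyclic C2–O1 ether and both stereocentres untouched.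

**Compound list**
1 | 2,4,6-trihydroxybenzaldehyde | O=Cc1c(O)cc(O)cc1O | starting material
2 | 2,4-bis(benzyloxy)-6-hydroxybenzaldehyde | O=Cc1c(O)cc(OCc2ccccc2)cc1OCc1ccccc1 | intermediate
3 | 3,5-bis(benzyloxy)-2-(hydroxymethyl)phenol (salicyl alcohol) | OCc1c(O)cc(OCc2ccccc2)cc1OCc1ccccc1 | intermediate
4 | 3,5-bis(benzyloxy)-2-[(4-methylbenzenesulfonyl)methyl]phenol | Cc1ccc(cc1)S(=O)(=O)Cc1c(O)cc(OCc2ccccc2)cc1OCc1ccccc1 | intermediate
5 | 1-[4-(benzyloxy)phenyl]-2-bromoethan-1-one | O=C(CBr)c1ccc(OCc2ccccc2)cc1 | starting material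
6 | 3,4,5-tris(benzyloxy)benzoic acid | OC(=O)c1cc(OCc2ccccc2)c(OCc2ccccc2)c(OCc2ccccc2)c1 | starting material
7 | 2-[4-(benzyloxy)phenyl]-2-oxoethyl 3,4,5-tris(benzyloxy)benzoate | O=C(COC(=O)c1cc(OCc2ccccc2)c(OCc2ccccc2)c(OCc2ccccc2)c1)c1ccc(OCc2ccccc2)cc1 | intermediate
8 | 3,5-bis(benzyloxy)-6-methylidenecyclohexa-2,4-dien-1-one (o-quinone methide) | C=C1C(=O)C=C(OCc2ccccc2)C=C1OCc1ccccc1 | intermediate
9 | (2R)-1-[4-(benzyloxy)phenyl]-3-[2,4-bis(benzyloxy)-6-hydroxyphenyl]-1-oxopropan-2-yl 3,4,5-tris(benzyloxy)benzoate (keto-phenol) | O=C(c1ccc(OCc2ccccc2)cc1)[C@H](OC(=O)c1cc(OCc2ccccc2)c(OCc2ccccc2)c(OCc2ccccc2)c1)Cc1c(O)cc(OCc2ccccc2)cc1OCc1ccccc1 | intermediate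
10 | (2RS,3R)-5,7-bis(benzyloxy)-2-[4-(benzyloxy)phenyl]-2-hydroxy-3,4-dihydro-2H-chromen-3-yl 3,4,5-tris(benzyloxy)benzoate (hemiketal, both C2 epimers) | OC1(c2ccc(OCc3ccccc3)cc2)Oc2cc(OCc3ccccc3)cc(OCc3ccccc3)c2C[C@H]1OC(=O)c1cc(OCc2ccccc2)c(OCc2ccccc2)c(OCc2ccccc2)c1 | intermediate
11 | cis-fused acyloxonium trifluoroacetate: 2-[3,4,5-tris(benzyloxy)phenyl]-1,3-dioxolan-2-ylium ring bridging O–C2 and O–C3 of the 5,7-bis(benzyloxy)-2-[4-(benzyloxy)phenyl]chromane, C3 R, bridge on the face of the C3–O bond | [C@]12(c3ccc(OCc4ccccc4)cc3)Oc3cc(OCc4ccccc4)cc(OCc4ccccc4)c3C[C@H]1OC(=[O+]2)c1cc(OCc2ccccc2)c(OCc2ccccc2)c(OCc2ccccc2)c1.[O-]C(=O)C(F)(F)F | intermediate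
12 | (2R,3R)-5,7-bis(benzyloxy)-2-[4-(benzyloxy)phenyl]-3,4-dihydro-2H-chromen-3-yl 3,4,5-tris(benzyloxy)benzoate | O=C(O[C@@H]1Cc2c(OCc3ccccc3)cc(OCc3ccccc3)cc2O[C@@H]1c1ccc(OCc2ccccc2)cc1)c1cc(OCc2ccccc2)c(OCc2ccccc2)c(OCc2ccccc2)c1 | intermediate
13 | (2R,3R)-5,7-dihydroxy-2-(4-hydroxyphenyl)-3,4-dihydro-2H-chromen-3-yl 3,4,5-trihydroxybenzoate, (−)-epiafzelechin 3-O-gallate | O=C(O[C@@H]1Cc2c(O)cc(O)cc2O[C@@H]1c1ccc(O)cc1)c1cc(O)c(O)c(O)c1 | target

**Totals**
Total step count: 5.
Longest linear sequence: 4 steps (1 → 2 → 4 → 12 → 13); step 3 is the convergent branch.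

**Three steps most likely to fail**

Step 4. The enantioselectivity of the Michael addition is unproven for an α-acyloxy enolate and an o-quinone methide. The enolate may also shift its acyl group. On acidification the cation may lose H-3 to give the achiral enol ester (eroding ee) or lose the gallate. The fallback sets out from bromoketone 5 (using 4 and 6) and comes back at hemiketal 10. Bromoketone 5 is heated with sodium formate in aqueous ethanol to give 2-[4-(benzyloxy)phenyl]-2-oxoethyl formate F1, which is hydrolysed in the same pot to 1-[4-(benzyloxy)phenyl]-2-hydroxyethan-1-one F2. F2 is added as its zinc enediolate under dinuclear zinc–ProPhenol catalysis (Et2Zn, the ligand enantiomer giving 3R, THF) to o-quinone methide 8 released from 4; this catalyst is established for α-hydroxy aryl ketone donors. The product is (3R)-5,7-bis(benzyloxy)-2-[4-(benzyloxy)phenyl]chromane-2,3-diol F3. Steglich esterification of its secondary 3-OH with acid 6 (EDC, DMAP, CH2Cl2) gives 10, which is reduced with Et3SiH/CF3CO2H as in step 4 to 12.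

Step 2. The salicyl alcohol 3 may oligomerise under acid, or the very electron-rich sulfone 4 may be too labile to store. The fallback sets out from aldehyde 2 and comes back at o-quinone methide 8 in the flask of step 4. Reductive amination of 2 with dimethylamine (NaBH(OAc)3, DCE) gives 3,5-bis(benzyloxy)-2-[(dimethylamino)methyl]phenol F4, so no benzylic alcohol ever meets acid. Methyl iodide in acetone gives [2,4-bis(benzyloxy)-6-hydroxyphenyl]-N,N,N-trimethylmethanaminium iodide F5, which loses trimethylamine with Cs2CO3 under the step 4 conditions to give 8.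

Step 1. Over-benzylation or C-benzylation of the phloroglucinol core may lower the yield of the 2,4-dibenzyl ether. The fallback sets out from 1 and comes back at 2. Exhaustive benzylation (BnBr 3.5 equiv, K2CO3, DMF, 60 °C) gives 2,4,6-tris(benzyloxy)benzaldehyde F6. Chelation-controlled removal of one benzyl group ortho to the formyl group (MgBr2·OEt2, PhMe/Et2O, reflux) then gives 2.

**Further compounds**
F1 | step 4 | 2-[4-(benzyloxy)phenyl]-2-oxoethyl formate | O=COCC(=O)c1ccc(OCc2ccccc2)cc1
F2 | step 4 | 1-[4-(benzyloxy)phenyl]-2-hydroxyethan-1-one | O=C(CO)c1ccc(OCc2ccccc2)cc1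
F3 | step 4 | (3R)-5,7-bis(benzyloxy)-2-[4-(benzyloxy)phenyl]chromane-2,3-diol | OC1(c2ccc(OCc3ccccc3)cc2)Oc2cc(OCc3ccccc3)cc(OCc3ccccc3)c2C[C@H]1O
F4 | step 2 | 3,5-bis(benzyloxy)-2-[(dimethylamino)methyl]phenol | CN(C)Cc1c(O)cc(OCc2ccccc2)cc1OCc1ccccc1
F5 | step 2 | [2,4-bis(benzyloxy)-6-hydroxyphenyl]-N,N,N-trimethylmethanaminium iodide | C[N+](C)(C)Cc1c(O)cc(OCc2ccccc2)cc1OCc1ccccc1.[I-]
F6 | step 1 | 2,4,6-tris(benzyloxy)benzaldehyde | O=Cc1c(OCc2ccccc2)cc(OCc2ccccc2)cc1OCc1ccccc1
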